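**Plan**

Locants (lignan usage): C-7 and C-7' are the two ArCH–O carbons; C-8 is the carbinol ring-fusion carbon (joined to C-7 and C-9H2); C-8' is the CH ring-fusion carbon (joined to C-7' and C-9'H2). Ring A = O–C-7'–C-8'–C-8–C-9, ring B = C-7–O–C-9'–C-8'–C-8. Ts = 4-toluenesulfonyl, TBS = tert-butyldimethylsilyl.
Retrosynthesis: the phenols are masked as tosylates and the C-9 methylene is taken back to a lactone carbonyl; ring A is then cut at O(7')–C-9 and the ring fusion at C-8–C-8', which opens both rings to an acyclic cis-epoxy ether ester. This is cut at the oxirane (Z-alkene, alkyne), at the C-7–O–C-9' ether (β-hydroxy ester + propargylic bromide) and at C-7–C-8 (aroyl chloride + silyl glycolate).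
Forward: the chain is joined by C-acylation (C-7–C-8) and O-alkylation (O–C-9'); both rings then arise in one flask, ring B first (C-8–C-8') and ring A, as a γ-lactone (O–C-9), directly after it; the lactone carbonyl is finally taken down to CH2 without opening ring A.
Stereochemistry: C-7 from Ru-catalysed asymmetric transfer hydrogenation; C-7' and C-8' from Jacobsen epoxidation of the Z-alkene (C-8' is inverted in the key step, which turns the cis-oxirane into the exo aryl group); C-8 from 1,3-allylic strain in the key step, checked by the lactonisation that only the cis isomer can undergo.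
Enabling feature: ring A is a 3-hydroxytetrahydrofuran, i.e. a reduced α-hydroxy-γ-butyrolactone, and a γ-lactone is what an ester enolate and an oxirane give. O–C-7'–C-8' is read as a cis-oxirane and C-8(O)–C-9 as an α-silyloxy ester, and the C-7–O–C-9' ether already holds the enolate carbon five atoms from the oxirane carbon.

Key step: step 11

Remark: the ester α-carbon (the later C-8) is carried as a mixture of epimers from the keto ester to the epoxide and is written without descriptor, because it becomes the planar enolate carbon in the key step.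

**Route**

Step 1
Reactants: 1 4-iodo-2-methoxyphenol
Product: 2 4-iodo-2-methoxyphenyl 4-methylbenzenesulfonate
Conditions: TsCl, Et3N, DMAP (cat.), CH2Cl2, 0 °C → rt
Reagents that add atoms: 4-toluenesulfonyl chloride (TsCl), Cc1ccc(cc1)S(=O)(=O)Cl
Why: Base-mediated O-sulfonylation of the phenol should be clean, and the tosylate makes the arene electron-poor, which later protects the aryl epoxide and the benzylic ethers from acid-type ionisation.

Step 2
Reactants: 2 4-iodo-2-methoxyphenyl 4-methylbenzenesulfonate; 3 prop-2-yn-1-ol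
Product: 4 3-[3-methoxy-4-(tosyloxy)phenyl]prop-2-yn-1-ol
Conditions: Pd(PPh3)2Cl2 (2 mol %), CuI (4 mol %), Et3N, THF, rt
Reagents that add atoms: none
Why: Sonogashira coupling takes place at the C–I bond at room temperature, while the aryl sulfonate C–O bond is inert to the zerovalent palladium catalyst under these conditions.

Step 3
Reactants: 4 3-[3-methoxy-4-(tosyloxy)phenyl]prop-2-yn-1-ol
Product: 5 4-(3-bromoprop-1-yn-1-yl)-2-methoxyphenyl 4-methylbenzenesulfonate
Conditions: CBr4, PPh3, CH2Cl2, 0 °C
Reagents that add atoms: carbon tetrabromide, BrC(Br)(Br)Br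
Why: Appel reaction, in which the alkoxyphosphonium ion of the primary propargylic alcohol is displaced by bromide under neutral conditions that leave alkyne and sulfonate untouched.

Step 4
Reactants: 6 vanillic acid (4-hydroxy-3-methoxybenzoic acid)
Product: 7 3-methoxy-4-(tosyloxy)benzoic acid
Conditions: TsCl, NaOH (aq.), THF, 0 °C → rt; then HCl (aq.)
Reagents that add atoms: 4-toluenesulfonyl chloride (TsCl), Cc1ccc(cc1)S(=O)(=O)Cl
Why: Schotten–Baumann sulfonylation, in which the phenoxide is sulfonylated in aqueous base while any mixed carboxylic–sulfonic anhydride is hydrolysed back to the carboxylate, so that only the phenol ends up protected.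

Step 5
Reactants: 8 methyl glycolate
Product: 9 methyl 2-[(tert-butyldimethylsilyl)oxy]acetate
Conditions: TBSCl, imidazole, DMF, rt
Reagents that add atoms: tert-butyldimethylsilyl chloride (TBSCl), CC(C)(C)[Si](C)(C)Cl
Why: Standard imidazole-promoted silylation of a primary alcohol gives the silyl glycolate, whose lithium enolate is a well-behaved C-nucleophile.

Step 6
Reactants: 7 3-methoxy-4-(tosyloxy)benzoic acid; 9 methyl 2-[(tert-butyldimethylsilyl)oxy]acetate
Product: 12 methyl 2-[(tert-butyldimethylsilyl)oxy]-3-[3-methoxy-4-(tosyloxy)phenyl]-3-oxopropanoate, via acid chloride 10 (not isolated), via lithium enolate 11 (not isolated)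
Conditions: 7: (COCl)2, DMF (cat.), CH2Cl2, rt, evaporation; 9 (2.1 equiv): LiN(iPr)2 (2.1 equiv), THF, −78 °C; 10 added at −78 °C; AcOH
Reagents that add atoms: none
Why: Acid chloride formation with oxalyl chloride and Claisen-type C-acylation of the lithium ester enolate, in which the second equivalent of enolate deprotonates the more acidic β-keto ester as it forms and so prevents a second acylation.

Step 7
Reactants: 12 methyl 2-[(tert-butyldimethylsilyl)oxy]-3-[3-methoxy-4-(tosyloxy)phenyl]-3-oxopropanoate
Product: 13 methyl (3R)-2-[(tert-butyldimethylsilyl)oxy]-3-hydroxy-3-[3-methoxy-4-(tosyloxy)phenyl]propanoate (C-2 epimers)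
Conditions: RuCl(p-cymene)[(S,S)-TsDPEN] (1 mol %), HCO2H/Et3N (5:2), CH2Cl2, rt
Reagents that add atoms: none
Why: Noyori-type asymmetric transfer hydrogenation of the aryl ketone, in which the ruthenium hydride attacks the carbonyl face selected by the aryl–arene contact with the (S,S)-ligand and is expected to give the (3R)-carbinol (the usual sense for aryl ketones, the descriptor being R because C-2 outranks the aryl group), while C-2 epimerises through the enol and is without consequence later.

Step 8
Reactants: 13 methyl (3R)-2-[(tert-butyldimethylsilyl)oxy]-3-hydroxy-3-[3-methoxy-4-(tosyloxy)phenyl]propanoate; 5 4-(3-bromoprop-1-yn-1-yl)-2-methoxyphenyl 4-methylbenzenesulfonate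
Product: 14 methyl (3R)-2-[(tert-butyldimethylsilyl)oxy]-3-[3-methoxy-4-(tosyloxy)phenyl]-3-({3-[3-methoxy-4-(tosyloxy)phenyl]prop-2-yn-1-yl}oxy)propanoate
Conditions: Ag2O, 4 Å molecular sieves, CH2Cl2, rt, dark
Reagents that add atoms: none
Why: Silver-oxide-assisted Williamson etherification with the activated propargylic bromide alkylates the only free hydroxyl without generating an alkoxide, so that retro-aldol cleavage and 1,2-silyl migration of the β-hydroxy-α-silyloxy ester should not compete, and C-7 is not touched.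

Step 9
Reactants: 14 the propargylic ether of step 8
Product: 15 methyl (3R)-2-[(tert-butyldimethylsilyl)oxy]-3-[3-methoxy-4-(tosyloxy)phenyl]-3-({(2Z)-3-[3-methoxy-4-(tosyloxy)phenyl]prop-2-en-1-yl}oxy)propanoate
Conditions: H2 (1 atm), Pd/CaCO3 poisoned with Pb(OAc)2 (Lindlar catalyst), quinoline, EtOAc, rt
Reagents that add atoms: none
Why: Lindlar semihydrogenation adds hydrogen syn to the alkyne and stops at the (Z)-alkene, and the poisoned catalyst does not hydrogenolyse the benzylic ether or the sulfonates.

Step 10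
Reactants: 15 the (Z)-alkene of step 9
Product: 16 methyl (3R)-2-[(tert-butyldimethylsilyl)oxy]-3-[3-methoxy-4-(tosyloxy)phenyl]-3-({(2S,3R)-3-[3-methoxy-4-(tosyloxy)phenyl]oxiran-2-yl}methoxy)propanoate (cis-epoxide)
Conditions: (R,R)-(salen)MnCl (5 mol %; salen = dianion of N,N'-bis(3,5-di-tert-butylsalicylidene)cyclohexane-1,2-diamine), 4-phenylpyridine N-oxide, NaOCl (aq., pH 11.3), CH2Cl2, 0 °C
Reagents that add atoms: sodium hypochlorite, [Na+].[O-]Cl
Why: Jacobsen epoxidation, the method of choice for cis-1,2-disubstituted aryl alkenes, transfers oxygen from the oxo-manganese salen species to one enantioface under catalyst control (the (R,R)-complex is expected to give the benzylic-R, (2S,3R) oxirane by analogy with cis-β-methylstyrene), the remote C-7 centre having no influence and the electron-poor aryl group keeping the cis-epoxide from ionising.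

Step 11
Reactants: 16 the cis-epoxy ester of step 10
Product: 20 (3S,3aR,6R,6aR)-6a-hydroxy-3,6-bis[3-methoxy-4-(tosyloxy)phenyl]tetrahydro-1H,3H-furo[3,4-c]furan-1-one, via lithium enolate 17 (not isolated), via lithium alkoxide 18 (not isolated), via silyl lactone 19 (not isolated)
Conditions: LiN(iPr)2 (1.1 equiv), THF, −78 °C, then −78 → 0 °C; then AcOH, Bu4NF, THF, 0 °C → rt
Reagents that add atoms: none
Why: Deprotonation at C-8 gives the α-silyloxy ester enolate 17, whose carbon attacks the oxirane carbon C-8' from the side opposite its C–O bond, and the lithium alkoxide 18 set free at C-7' adds to the neighbouring ester and expels methoxide (a silyl group that has wandered to O-7' is removed by the fluoride/acetic acid finish, after which the γ-hydroxy ester lactonises in the same way). The closest known reaction types are the intramolecular opening of epoxides by ester and nitrile enolates (Stork-type epoxy ester cyclisation) and the γ-lactone synthesis from enolates and epoxides. Ring B closes in the 5-exo-tet mode (enolate exocyclic, oxirane C–O bond outside the new ring) and ring A by 5-exo-trig acyl substitution. C-8' is set by inversion at the oxirane carbon and C-7' is carried over unchanged, so that the cis-oxirane becomes the C-7' aryl group trans to C-9' (exo); C-8 is set in the C–C bond-forming event by 1,3-allylic strain, which places H-7 and not the aryl group next to the enolate C=C(OLi)OMe unit and so puts the silyloxy group cis to the C-7 aryl group and the ester cis to the C-7' alkoxide. The step needs C- over O-alkylation, 5-exo over 6-endo attack and ring closure faster than E1cB loss of the C-7 ether oxygen: the first is secured by ring size (O-alkylation would give a seven-membered ketene acetal), the second by the Lewis-acid-free conditions and the electron-poor tosyloxyaryl group, which leaves the benzylic carbon without cationic character, and the third by forming the enolate at −78 °C and warming only as far as the intramolecular opening requires. Only the diastereomer with ester and alkoxide cis can lactonise, so formation of 20 checks all four stereocentres at once.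

Step 12
Reactants: 20 the hydroxy lactone of step 11
Product: 21 (3S,3aR,6R,6aR)-3,6-bis[3-methoxy-4-(tosyloxy)phenyl]tetrahydro-1H,3H-furo[3,4-c]furan-1,6a-diol (lactol, both C-1 anomers)
Conditions: iBu2AlH (2.5 equiv), CH2Cl2, −78 °C; potassium sodium tartrate (aq.)
Reagents that add atoms: none
Why: Half-reduction of a γ-lactone with iBu2AlH at −78 °C stops at the lactol because the tetrahedral aluminium alkoxide does not collapse at this temperature, the first equivalent being consumed by the tertiary hydroxyl and the ring A C–O bonds made in step 11 staying in place.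

Step 13
Reactants: 21 the lactol of step 12
Product: 22 (1S,3aS,4R,6aR)-1,4-bis[3-methoxy-4-(tosyloxy)phenyl]tetrahydro-1H,3H-furo[3,4-c]furan-3a-ol
Conditions: Et3SiH, TMSOTf (cat.), CH2Cl2, −78 → −40 °C; NaHCO3 (aq.)
Reagents that add atoms: none
Why: Ionic hydrogenation of the lactol, in which acid-induced loss of the anomeric oxygen gives the cyclic oxocarbenium ion at C-9 that takes hydride from the silane, while the tosyloxyaryl-substituted benzylic C–O bonds are too electron-poor to ionise and no stereocentre is formed.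

Step 14
Reactants: 22 the bis-tosylate of step 13
Product: 23 8-hydroxypinoresinol, (1S,3aS,4R,6aR)-1,4-bis(4-hydroxy-3-methoxyphenyl)tetrahydro-1H,3H-furo[3,4-c]furan-3a-ol
Conditions: KOH, MeOH/THF/H2O, 55 °C; then NH4Cl (aq.)
Reagents that add atoms: none
Why: Saponification of the two aryl sulfonates by hydroxide attack at sulfur releases the phenoxides, the furofuran ethers and the tertiary alcohol being stable to base, and mild acidification gives the target.

**Compound list**

1 | 4-iodo-2-methoxyphenol | COc1cc(I)ccc1O | starting material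
2 | 4-iodo-2-methoxyphenyl 4-methylbenzenesulfonate | COc1cc(I)ccc1OS(=O)(=O)c1ccc(C)cc1 | intermediate
3 | prop-2-yn-1-ol | OCC#C | starting material
4 | 3-[3-methoxy-4-(tosyloxy)phenyl]prop-2-yn-1-ol | COc1cc(C#CCO)ccc1OS(=O)(=O)c1ccc(C)cc1 | intermediate
5 | 4-(3-bromoprop-1-yn-1-yl)-2-methoxyphenyl 4-methylbenzenesulfonate | COc1cc(C#CCBr)ccc1OS(=O)(=O)c1ccc(C)cc1 | intermediate
6 | vanillic acid | COc1cc(C(=O)O)ccc1O | starting material
7 | 3-methoxy-4-(tosyloxy)benzoic acid | COc1cc(C(=O)O)ccc1OS(=O)(=O)c1ccc(C)cc1 | intermediate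
8 | methyl glycolate | COC(=O)CO | starting material
9 | methyl 2-[(tert-butyldimethylsilyl)oxy]acetate | COC(=O)CO[Si](C)(C)C(C)(C)C | intermediate
10 | 3-methoxy-4-(tosyloxy)benzoyl chloride | COc1cc(C(=O)Cl)ccc1OS(=O)(=O)c1ccc(C)cc1 | intermediate
11 | lithium enolate of 9 | [Li+].COC([O-])=CO[Si](C)(C)C(C)(C)C | intermediate
12 | methyl 2-[(tert-butyldimethylsilyl)oxy]-3-[3-methoxy-4-(tosyloxy)phenyl]-3-oxopropanoate | COC(=O)C(O[Si](C)(C)C(C)(C)C)C(=O)c1ccc(OS(=O)(=O)c2ccc(C)cc2)c(OC)c1 | intermediate
13 | methyl (3R)-2-[(tert-butyldimethylsilyl)oxy]-3-hydroxy-3-[3-methoxy-4-(tosyloxy)phenyl]propanoate, C-2 epimers | O[C@H](c1ccc(OS(=O)(=O)c2ccc(C)cc2)c(OC)c1)C(O[Si](C)(C)C(C)(C)C)C(=O)OC | intermediate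
14 | propargylic ether of 13 with 5, (3R) | COc1cc(C#CCO[C@H](c2ccc(OS(=O)(=O)c3ccc(C)cc3)c(OC)c2)C(O[Si](C)(C)C(C)(C)C)C(=O)OC)ccc1OS(=O)(=O)c1ccc(C)cc1 | intermediate
15 | (Z)-alkene from 14, (3R) | COc1cc(/C=C\CO[C@H](c2ccc(OS(=O)(=O)c3ccc(C)cc3)c(OC)c2)C(O[Si](C)(C)C(C)(C)C)C(=O)OC)ccc1OS(=O)(=O)c1ccc(C)cc1 | intermediate
16 | cis-epoxy ester, (3R) with (2S,3R)-oxirane | COc1cc([C@H]2O[C@H]2CO[C@H](c2ccc(OS(=O)(=O)c3ccc(C)cc3)c(OC)c2)C(O[Si](C)(C)C(C)(C)C)C(=O)OC)ccc1OS(=O)(=O)c1ccc(C)cc1 | intermediate
17 | lithium enolate of 16 | [Li+].COc1cc([C@H]2O[C@H]2CO[C@H](c2ccc(OS(=O)(=O)c3ccc(C)cc3)c(OC)c2)C(O[Si](C)(C)C(C)(C)C)=C([O-])OC)ccc1OS(=O)(=O)c1ccc(C)cc1 | intermediate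
18 | lithium alkoxide of the ring B tetrahydrofuran ester (ring A still open, all centres as in 20) | [Li+].COc1cc([C@@H]([O-])[C@H]2CO[C@H](c3ccc(OS(=O)(=O)c4ccc(C)cc4)c(OC)c3)[C@@]2(O[Si](C)(C)C(C)(C)C)C(=O)OC)ccc1OS(=O)(=O)c1ccc(C)cc1 | intermediate
19 | 6a-O-TBS ether of lactone 20 | COc1cc([C@H]2OC(=O)[C@]3(O[Si](C)(C)C(C)(C)C)[C@@H](c4ccc(OS(=O)(=O)c5ccc(C)cc5)c(OC)c4)OC[C@H]23)ccc1OS(=O)(=O)c1ccc(C)cc1 | intermediate
20 | (3S,3aR,6R,6aR)-6a-hydroxy-3,6-bis[3-methoxy-4-(tosyloxy)phenyl]tetrahydro-1H,3H-furo[3,4-c]furan-1-one | COc1cc([C@H]2OC(=O)[C@]3(O)[C@@H](c4ccc(OS(=O)(=O)c5ccc(C)cc5)c(OC)c4)OC[C@H]23)ccc1OS(=O)(=O)c1ccc(C)cc1 | intermediate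
21 | lactol of 20 (C-1 anomers) | COc1cc([C@H]2OC(O)[C@]3(O)[C@@H](c4ccc(OS(=O)(=O)c5ccc(C)cc5)c(OC)c4)OC[C@H]23)ccc1OS(=O)(=O)c1ccc(C)cc1 | intermediate
22 | (1S,3aS,4R,6aR)-1,4-bis[3-methoxy-4-(tosyloxy)phenyl]tetrahydro-1H,3H-furo[3,4-c]furan-3a-ol | COc1cc([C@H]2OC[C@]3(O)[C@@H](c4ccc(OS(=O)(=O)c5ccc(C)cc5)c(OC)c4)OC[C@H]23)ccc1OS(=O)(=O)c1ccc(C)cc1 | intermediate
23 | 8-hydroxypinoresinol | COc1cc([C@H]2OC[C@]3(O)[C@@H](c4ccc(O)c(OC)c4)OC[C@H]23)ccc1O | target

**Count**

Total steps: 14. Longest linear sequence: 10 steps (4, 6, 7, 8, 9, 10, 11, 12, 13, 14).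

**Steps most likely to fail**

1. Step 11. What may go wrong: E1cB loss of the C-7 ether oxygen (cleavage of the tether) from the tetrasubstituted enolate before the oxirane is opened, or C–C bond formation on the enolate face that leaves the ester and the C-7' alkoxide trans, so that ring A cannot close. Fallback (the C-8 oxygen is introduced last, by enolate oxidation on the finished bicycle): it sets out from acid 7 (as its chloride 10) and bromide 5 and returns at lactone 20. Acylation of the magnesium enolate of potassium methyl malonate (MgCl2, Et3N, MeCN) with 10, followed by decarboxylation, gives methyl 3-[3-methoxy-4-(tosyloxy)phenyl]-3-oxopropanoate F1. The transfer hydrogenation of step 7 gives methyl (3S)-3-hydroxy-3-[3-methoxy-4-(tosyloxy)phenyl]propanoate F2, with the same spatial sense as 13. Ag2O etherification with 5 gives the propargylic ether F3, Lindlar semihydrogenation the (Z)-alkene F4, and Jacobsen epoxidation the cis-epoxy ester F5. LiN(iPr)2 (THF, −78 → 0 °C) should then give the C-8-unsubstituted cis-fused lactone F6; the less hindered enolate should open the oxirane faster, and both C-8 epimers converge because C-8–H is epimerisable. Hydroxylation of the potassium enolate of F6 (KN(SiMe3)2, 2-(phenylsulfonyl)-3-phenyloxaziridine, THF, −78 °C) on the convex face, the only open one on the cis-fused bicycle, gives 20.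

2. Step 10. What may go wrong: leakage of the cis-alkene to trans-epoxide through bond rotation in the radical intermediate, and incomplete enantioface selection; both would be carried into C-7'/C-8' stereoisomers of 20. Fallback (the oxirane is made before fragment union by Sharpless asymmetric epoxidation, where the allylic hydroxyl binds the titanium tartrate and concerted oxygen transfer keeps the cis geometry): it sets out from alcohol 4 and carbinol 13 and returns at 16. Lindlar semihydrogenation of 4 gives the (Z)-allylic alcohol F7. Ti(OiPr)4, L-(+)-diethyl tartrate, t-BuOOH and 4 Å molecular sieves (CH2Cl2, −20 °C) should give the (2S,3R)-epoxy alcohol F8. Tf2O and 2,6-lutidine at −78 °C give the epoxy triflate F9, which alkylates 13 in the presence of 2,6-di-tert-butyl-4-methylpyridine (CH2Cl2, 0 °C) to give 16.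

3. Step 8. What may go wrong: sluggish alkylation of the hindered benzylic hydroxyl, so that silyl migration from O-2 to O-3 or decomposition of the propargylic bromide takes over. Fallback (acid-catalysed imidate alkylation through the aryl-stabilised propargylic cation, without silver or a basic oxide): it sets out from alcohol 4 and returns at 14. Cl3CCN and DBU (cat.) convert 4 into the trichloroacetimidate F10, and 13 is alkylated with F10 under TfOH catalysis (CH2Cl2, −20 °C) to give 14.

**Further compounds**

F1 | step 11 | methyl 3-[3-methoxy-4-(tosyloxy)phenyl]-3-oxopropanoate | COC(=O)CC(=O)c1ccc(OS(=O)(=O)c2ccc(C)cc2)c(OC)c1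
F2 | step 11 | methyl (3S)-3-hydroxy-3-[3-methoxy-4-(tosyloxy)phenyl]propanoate | O[C@H](c1ccc(OS(=O)(=O)c2ccc(C)cc2)c(OC)c1)CC(=O)OC
F3 | step 11 | propargylic ether of F2 with 5 | COc1cc(C#CCO[C@H](c2ccc(OS(=O)(=O)c3ccc(C)cc3)c(OC)c2)CC(=O)OC)ccc1OS(=O)(=O)c1ccc(C)cc1
F4 | step 11 | (Z)-alkene from F3 | COc1cc(/C=C\CO[C@H](c2ccc(OS(=O)(=O)c3ccc(C)cc3)c(OC)c2)CC(=O)OC)ccc1OS(=O)(=O)c1ccc(C)cc1
F5 | step 11 | cis-epoxy ester from F4, (2S,3R)-oxirane | COc1cc([C@H]2O[C@H]2CO[C@H](c2ccc(OS(=O)(=O)c3ccc(C)cc3)c(OC)c2)CC(=O)OC)ccc1OS(=O)(=O)c1ccc(C)cc1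
F6 | step 11 | cis-fused 3,6-diaryl-tetrahydro-1H,3H-furo[3,4-c]furan-1-one lacking the 6a-hydroxyl | COc1cc([C@H]2OC(=O)[C@@H]3[C@@H](c4ccc(OS(=O)(=O)c5ccc(C)cc5)c(OC)c4)OC[C@H]23)ccc1OS(=O)(=O)c1ccc(C)cc1
F7 | step 10 | (2Z)-3-[3-methoxy-4-(tosyloxy)phenyl]prop-2-en-1-ol | COc1cc(/C=C\CO)ccc1OS(=O)(=O)c1ccc(C)cc1
F8 | step 10 | {(2S,3R)-3-[3-methoxy-4-(tosyloxy)phenyl]oxiran-2-yl}methanol | COc1cc([C@H]2O[C@H]2CO)ccc1OS(=O)(=O)c1ccc(C)cc1
F9 | step 10 | trifluoromethanesulfonate of F8 | COc1cc([C@H]2O[C@H]2COS(=O)(=O)C(F)(F)F)ccc1OS(=O)(=O)c1ccc(C)cc1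
F10 | step 8 | 3-[3-methoxy-4-(tosyloxy)phenyl]prop-2-yn-1-yl 2,2,2-trichloroacetimidate | COc1cc(C#CCOC(=N)C(Cl)(Cl)Cl)ccc1OS(=O)(=O)c1ccc(C)cc1
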